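## Retrosynthetic overview

1. The pyranone is bought intact as methyl ether 1. Radical bromination of its 6-methyl group gives bromide 2, an enolonium-type (a2) synthon: the alpha-carbon of the masked ketone, normally a vinylogous enolate nucleophile, is used as the electrophile.
2. Ring A–CO bond: Friedel–Crafts acylation of arene 3 with acid chloride 4 gives benzophenone 5, the sterically most tolerant way to the crowded ketone.
3. Key disconnection: the ring B C6–CH2 bond, made late between the two complete halves. The ketone of 5 directs C–H borylation to boronate 6, which is coupled with 2 to give 7.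
4. Global O-demethylation of 7 gives target 8.
5. Ring order: no ring is built; ring A, ring B and the pyranone all come from the starting materials.

Assumption: the target has no stereocentre and no stable atropisomer, so it is made as the achiral compound drawn; 1-ethyl-3,5-dimethoxybenzene is taken as a catalogue compound.

## Route

Step 1
Reactants: 1 4-methoxy-6-methyl-2H-pyran-2-one
Product: 2 6-(bromomethyl)-4-methoxy-2H-pyran-2-one
Conditions: NBS (1.05 equiv), (PhCO2)2 (5 mol %), CCl4, reflux, 3 h
Reagents that add atoms: N-bromosuccinimide, O=C1CCC(=O)N1Br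
Why: Wohl–Ziegler radical bromination; the 6-methyl group is the only allylic-type C–H, and radical rather than ionic conditions keep bromine off C3 of the pyranone.

Step 2
Reactants: 3 1-ethyl-3,5-dimethoxybenzene; 4 2-methoxybenzoyl chloride
Product: 5 (2-ethyl-4,6-dimethoxyphenyl)(2-methoxyphenyl)methanone
Conditions: AlCl3 (1.2 equiv), CH2Cl2, −10 to 0 °C, 2 h; cold 1 M HCl
Reagents that add atoms: none
Why: Friedel–Crafts acylation; the acylium ion attacks C2 of 3 (para to one methoxy group, ortho to the other) in preference to the position between both methoxy groups, as is usual for orcinol dimethyl ether, and the low temperature avoids demethylation next to the new ketone.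

Step 3
Reactants: 5 (2-ethyl-4,6-dimethoxyphenyl)(2-methoxyphenyl)methanone; 2 6-(bromomethyl)-4-methoxy-2H-pyran-2-one
Product: 7 6-[2-(2-ethyl-4,6-dimethoxybenzoyl)-3-methoxybenzyl]-4-methoxy-2H-pyran-2-one, via aryl pinacol boronate 6 (not isolated)
Conditions: [Ir(OMe)(cod)]2 (2.5 mol %), AsPh3 (10 mol %), B2pin2 (1.1 equiv), octane, 120 °C, 16 h; evaporate; then 2 (1.3 equiv), PdCl2(dppf) (5 mol %), K2CO3 (3 equiv), THF/H2O 10:1, 60 °C
Reagents that add atoms: bis(pinacolato)diboron, CC1(C)OB(OC1(C)C)B1OC(C)(C)C(C)(C)O1 (supplies the boronate group of 6; none of its atoms remain in 7)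
Why: Ketone-directed ortho C–H borylation with [Ir(OMe)(cod)]2/AsPh3 can only reach C6–H of ring B because ring A has no ortho hydrogen, and the aryl boronate then undergoes a PdCl2(dppf)-catalysed Suzuki–Miyaura sp2–sp3 coupling with bromide 2, whose CH2 carbon (normally the nucleophilic vinylogous enolate site of the pyranone) acts here as the enolonium-type electrophile.

Step 4
Reactants: 7 6-[2-(2-ethyl-4,6-dimethoxybenzoyl)-3-methoxybenzyl]-4-methoxy-2H-pyran-2-one
Product: 8 6-[2-(2-ethyl-4,6-dihydroxybenzoyl)-3-hydroxybenzyl]-4-hydroxy-2H-pyran-2-one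
Conditions: BBr3 (8 equiv), CH2Cl2, −78 °C to rt, 16 h; ice-water
Reagents that add atoms: none
Why: Lewis-acid ether cleavage (BBr3 demethylation); bromide attacks the methyl group of each boron-complexed aryl ether and of the vinylogous ester, while the hindered ketone and the 4-hydroxypyranone tolerate the reagent.

## Compound list

1 | 4-methoxy-6-methyl-2H-pyran-2-one | COc1cc(C)oc(=O)c1 | starting material
2 | 6-(bromomethyl)-4-methoxy-2H-pyran-2-one | COc1cc(CBr)oc(=O)c1 | intermediate
3 | 1-ethyl-3,5-dimethoxybenzene | CCc1cc(OC)cc(OC)c1 | starting material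
4 | 2-methoxybenzoyl chloride | COc1ccccc1C(Cl)=O | starting material
5 | (2-ethyl-4,6-dimethoxyphenyl)(2-methoxyphenyl)methanone | CCc1cc(OC)cc(OC)c1C(=O)c1ccccc1OC | intermediate
6 | (2-ethyl-4,6-dimethoxyphenyl)[2-methoxy-6-(4,4,5,5-tetramethyl-1,3,2-dioxaborolan-2-yl)phenyl]methanone | CCc1cc(OC)cc(OC)c1C(=O)c1c(OC)cccc1B1OC(C)(C)C(C)(C)O1 | intermediate
7 | 6-[2-(2-ethyl-4,6-dimethoxybenzoyl)-3-methoxybenzyl]-4-methoxy-2H-pyran-2-one | CCc1cc(OC)cc(OC)c1C(=O)c1c(OC)cccc1Cc1cc(OC)cc(=O)o1 | intermediate
8 | 6-[2-(2-ethyl-4,6-dihydroxybenzoyl)-3-hydroxybenzyl]-4-hydroxy-2H-pyran-2-one | CCc1cc(O)cc(O)c1C(=O)c1c(O)cccc1Cc1cc(O)cc(=O)o1 | target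

## Step count and risks

Total step count: 4. Longest linear sequence: 3 (steps 2, 3 and 4, from 3 and 4 to 8); step 1 is a one-step side branch.

Most likely to fail, first: step 3. The ketone of 5 is twisted and crowded, so the directed borylation may be slow or unselective, and the aqueous base can hydrolyse bromide 2 before it couples. The fallback fixes the boron site with a halogen that is bought in, and sets out from arene 3. Purchased 2-bromo-6-methoxybenzoic acid is converted with (COCl)2 and catalytic DMF into 2-bromo-6-methoxybenzoyl chloride F1. This acylates 3 (AlCl3, CH2Cl2, 0 °C) to give (2-bromo-6-methoxyphenyl)(2-ethyl-4,6-dimethoxyphenyl)methanone F2. Miyaura borylation of F2 (B2pin2, PdCl2(dppf), KOAc, dioxane, 90 °C) then gives boronate 6, where the fallback comes back to the route for the second half of step 3.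

Second: step 4. Four methyl ethers of two kinds must fall together; the pyranone vinylogous ester may lag behind the aryl ethers, or the electron-rich product may suffer under a large excess of BBr3. The fallback sets out from 7 and splits the unmasking into two orthogonal stages. LiCl in DMF at 120 °C removes the pyranone methyl group by SN2 attack at carbon, the pyranonate being a carboxylate-like leaving group. This gives 6-[2-(2-ethyl-4,6-dimethoxybenzoyl)-3-methoxybenzyl]-4-hydroxy-2H-pyran-2-one F3. A smaller excess of BBr3 (4 equiv, CH2Cl2, −78 to 0 °C) then cleaves only the three aryl ethers, and the fallback comes back to the route at 8.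

Third: step 1. Ring bromination at C3 and double bromination compete with the wanted radical reaction. The fallback sets out from 1 and reaches the bromide through the alcohol. SeO2 in dioxane at 160 °C (sealed tube) oxidises the methyl group to 4-methoxy-2-oxo-2H-pyran-6-carbaldehyde F4. NaBH4 in MeOH at 0 °C gives 6-(hydroxymethyl)-4-methoxy-2H-pyran-2-one F5. An Appel reaction (CBr4, PPh3, CH2Cl2, 0 °C) gives bromide 2, where the fallback comes back to the route.

## Further compounds

F1 | step 3 | 2-bromo-6-methoxybenzoyl chloride | COc1cccc(Br)c1C(Cl)=O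
F2 | step 3 | (2-bromo-6-methoxyphenyl)(2-ethyl-4,6-dimethoxyphenyl)methanone | CCc1cc(OC)cc(OC)c1C(=O)c1c(OC)cccc1Br
F3 | step 4 | 6-[2-(2-ethyl-4,6-dimethoxybenzoyl)-3-methoxybenzyl]-4-hydroxy-2H-pyran-2-one | CCc1cc(OC)cc(OC)c1C(=O)c1c(OC)cccc1Cc1cc(O)cc(=O)o1
F4 | step 1 | 4-methoxy-2-oxo-2H-pyran-6-carbaldehyde | COc1cc(C=O)oc(=O)c1
F5 | step 1 | 6-(hydroxymethyl)-4-methoxy-2H-pyran-2-one | COc1cc(CO)oc(=O)c1
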